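## The problem

The target is a phlorotannin of the fucofuroeckol type. A dibenzo[b,e][1,4]dioxin (rings B and C) shares ring C with a dibenzofuran (rings C and D), and a 3,5-dihydroxyphenyl ether (ring A) hangs on ring B. Twenty-four aromatic carbons carry eleven oxygens and there is no stereocentre, so the only things to control are where each oxygen sits and which oxygen joins which ring. Ring B is the hard part: five of its six carbons bear oxygen, in the order ring A ether, dioxin oxygen, dioxin oxygen, hydroxyl, hydrogen, hydroxyl, and substitution of a simpler arene cannot place three kinds of oxygen in that order. Ring C needs four oxygens and a carbon–carbon bond to ring D, and the dioxin must be attached in one orientation: the oxygen next to the ring A ether goes to dibenzofuran C2, the other to the bay carbon C1. The free heptaphenol is electron-rich and air-sensitive, so every hydroxyl stays alkylated until the last step; on the way, the aryl squarate ester, the enol ether beside a tertiary ether, and an aryl bromide facing an organolithium are the fragile points. Two features make the plan possible. The two adjacent dioxin oxygens of ring B sit on neighbouring carbons exactly as the two alkoxy carbons of a squarate do. Ring B is also symmetric about the axis through its C–H and the para carbon (the one whose oxygen is bound to dibenzofuran C2), apart from what the two flanking oxygens carry, so either flanking oxygen may close the dioxin as long as the other receives ring A.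

## Retrosynthesis

**Unmasking.** Target 21 is traced to the hepta-alkyl ether 20 by cutting six O–methyl bonds and one O–ethyl bond. Only alkyl–oxygen bonds are cut; the diaryl ether, dioxin and furan C–O bonds have sp2 carbon on both sides and resist BBr3. Keeping the polyphenol masked to the end avoids handling an oxidation-prone intermediate in any metal-mediated step.

**Ring A.** Cutting the ring A carbon–oxygen bond of 20 gives the pentacyclic phenol 19 and 1-bromo-3,5-dimethoxybenzene 2. Ring A is the simplest part of the molecule and is purchasable as the bromide, and 19 has exactly one free hydroxyl. The forward reaction is a copper-catalysed O-arylation of a di-ortho-substituted phenol.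

**Dioxin.** Phenol 19 comes from the isopropyl ether 18, and 18 from the bromo phenol 17 by cutting the bond between dibenzofuran C1 and a ring B oxygen. The neighbouring order, ring A first on the free hydroxyl of 17 and dioxin closure afterwards through the isopropoxy oxygen, was rejected. It would require an intermolecular coupling of a phenol that has a bromide placed for six-membered ring closure in the same molecule. Because both outer oxygens of ring B end as hydroxyl, the two orders lead to the same constitution. The free phenol of 17 is therefore used for the intramolecular closure, which asks only for a catalytic copper etherification.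

**Ring B.** Cutting the carbon–carbon bond between the phenol carbon and the ethoxy-bearing carbon of 17 leads to the 4-alkenyl-4-methoxycyclobutenone 14. Against stepwise oxygenation of a benzene, this cut delivers all five oxygens already differentiated: free OH from the ketene, aryloxy and isopropoxy from the squarate, methoxy from the capped carbinol, ethoxy from the enol ether. The forward reaction needs only heat.

**Cyclobutenone.** Cutting the bond from C4 to the vinyl group and the O–methyl bond of 14 gives the mixed squarate 10 and (Z)-1-bromo-2-ethoxyethene 11. The forward reaction must add the vinyllithium to the carbonyl next to the isopropoxy-bearing carbon. That carbonyl is conjugated with the weaker aryloxy donor and is further from the bulky aryl group, so electronics and sterics agree.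

**Mixed squarate.** Compound 10 is cut at the squarate–aryloxy bond into the chloro ester 9 and the bromodibenzofuranol 6; 9 comes from the dichloride 8 and squaric acid 7. A diaryl squarate already carrying ring A would save two steps, but its two carbonyls would be almost equally electrophilic and the regiocontrol of the addition would be lost. The isopropyl group is kept for that reason.

**Dibenzofuranol.** Compound 6 is cut at the C1–Br bond to phenol 5, at the benzyl ether to 4, at the ring C–ring D carbon–carbon bond to the diaryl ether 3, and at the ether bond to 4-(benzyloxy)-3-methoxyphenol 1 and bromide 2. This takes both aryl rings from purchasable materials in two bond-forming steps. The price is a bromination that must choose the phenol ring over the trialkoxy ring D.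

## Roads not taken

**Alternative 1:** The cut is the ring C–ring D carbon–carbon bond, made last. A bromo dibenzodioxin A2, carrying a 3,5-dimethoxyphenoxy group on ring C next to the bromide, would be treated with Pd(OAc)2, PCy3, K2CO3 and pivalic acid. Zerovalent palladium inserts into the C–Br bond and arylates an ortho C–H of the phenoxy ring, giving the hepta-O-methyl ether A1. The merits are real: the closing step is well precedented, ring D arrives as the same cheap phenoxy unit as ring A, and no bromide has to be placed in the dibenzofuran bay. The weakness is that A2 already contains the penta-oxygenated ring B and the correctly oriented dioxin, so the chief problem is only postponed. The bromide of A2 also sits between two oxygens on a very electron-rich ring, which slows oxidative addition. In the closing step this road is at least as good as the chosen one. The chosen plan sets against it a ring B made with every oxygen differentiated and one dioxin C–O bond in place before the ring exists.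

**Alternative 2:** The cut removes ring C entirely. The acid chloride A4 would give a benzofuranylketene with Et3N; [2+2] addition to di-tert-butoxyethyne A5, ring opening and closure onto the furan 3-carbon would form three carbon–carbon bonds and the dibenzofuran-1-ol A3. It is better than the chosen plan in one respect: the contiguous oxygens of ring C arrive by construction, with the bay oxygen free, so the bromination of step 4 disappears. Its weak points are these:
- The 2- and 3-oxygens are both tert-butyl ethers, yet one must become a dioxin oxygen and the other a hydroxyl.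
- The alkyne is sensitive and must be prepared, and A4 needs its own synthesis.
- Ring B is still unsolved, and joining a ring C diol to a ring B dielectrophile has nothing to fix the orientation of the dioxin.

The chosen plan is shorter to the dibenzofuran (two steps from purchasable arenes) and fixes the dioxin orientation by making its first C–O bond at the squarate stage.

**Alternative 3:** The cut removes ring A. The aryl ethynyl ether A7 would be heated with 3-ethoxycyclobutenone A8; the vinylketene adds to the alkyne, and ring opening and 6-electron closure give A6, with ring A as a 3-ethoxy-5-hydroxyphenyl group. This replaces the hindered O-arylation of step 12 with a neutral thermal reaction and is the better answer if that coupling fails for steric reasons. It spends three carbon–carbon bonds on the one ring that can be bought, needs two or three steps to turn a hindered electron-rich phenol into its ethynyl ether, and presupposes a pentacyclic phenol of the kind of 19. It is therefore a substitute for one step, not a solution to ring B. The chosen plan sets a single copper coupling with a metal-free fallback against it.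

Key step: step 9

Remark on the chemistry: 4-(benzyloxy)-3-methoxyphenol and (Z)-1-bromo-2-ethoxyethene are taken as purchasable; 14 and 16 are racemic and their stereocentres vanish on aromatisation.

## Route

Step 1
Reactants: 1 4-(benzyloxy)-3-methoxyphenol; 2 1-bromo-3,5-dimethoxybenzene
Product: 3 1-(benzyloxy)-4-(3,5-dimethoxyphenoxy)-2-methoxybenzene
Conditions: CuI (10 mol %), N,N-dimethylglycine·HCl, Cs2CO3, 1,4-dioxane, 90 °C
Reagents that add atoms: none
Why: Ullmann diaryl ether synthesis; amino-acid-ligated monovalent copper couples electron-rich phenols with electron-rich aryl bromides, and benzyl and methyl ethers are inert to carbonate.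

Step 2
Reactants: 3 1-(benzyloxy)-4-(3,5-dimethoxyphenoxy)-2-methoxybenzene
Product: 4 2-(benzyloxy)-3,7,9-trimethoxydibenzo[b,d]furan
Conditions: Pd(OAc)2 (10 mol %), K2CO3 (10 mol %), PivOH, air, 120 °C
Reagents that add atoms: none
Why: Intramolecular dehydrogenative biaryl coupling of a diaryl ether: divalent palladium palladates an electron-rich ortho carbon with pivalate assistance, the second C–H is cleaved in the palladacycle, reductive elimination closes the furan and air reoxidises zerovalent palladium. On ring C the open carbon para to the methoxy group should be preferred over the carbon wedged between two oxygens, and the two ortho carbons of ring D are equivalent.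

Step 3
Reactants: 4 2-(benzyloxy)-3,7,9-trimethoxydibenzo[b,d]furan
Product: 5 3,7,9-trimethoxydibenzo[b,d]furan-2-ol
Conditions: H2 (1 atm), Pd/C, EtOAc–MeOH, rt
Reagents that add atoms: none
Why: Hydrogenolysis of a benzyl aryl ether; the molecule holds no halogen or other reducible group at this stage.

Step 4
Reactants: 5 3,7,9-trimethoxydibenzo[b,d]furan-2-ol
Product: 6 1-bromo-3,7,9-trimethoxydibenzo[b,d]furan-2-ol
Conditions: NBS (1.0 equiv), i-Pr2NH (0.2 equiv), CH2Cl2, −78 to 0 °C
Reagents that add atoms: N-bromosuccinimide, O=C1CCC(=O)N1Br
Why: Amine-mediated ortho-bromination of a phenol: the N-bromoamine is delivered within a hydrogen-bonded phenol–amine pair to the ortho carbon, and C1 is the only free one (C3 carries methoxy, the para carbon is the ring fusion). The phenoxide-like ring should outrun the trialkoxy ring D when one equivalent is used cold.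

Step 5
Reactants: 7 squaric acid
Product: 8 3,4-dichlorocyclobut-3-ene-1,2-dione
Conditions: (COCl)2, DMF (cat.), CH2Cl2, 40 °C
Reagents that add atoms: oxalyl chloride, O=C(Cl)C(Cl)=O
Why: Vilsmeier-catalysed conversion of the two vinylogous acid hydroxyls into vinylogous acid chlorides, the standard preparation of squaric acid dichloride.

Step 6
Reactants: 8 3,4-dichlorocyclobut-3-ene-1,2-dione
Product: 9 3-chloro-4-(propan-2-yloxy)cyclobut-3-ene-1,2-dione
Conditions: i-PrOH (1.0 equiv), CH2Cl2, −20 °C to rt
Reagents that add atoms: propan-2-ol, CC(C)O
Why: Addition–elimination at a vinylogous acid chloride; the first alkoxy group donates into the dione and deactivates the second C–Cl bond, so one equivalent of alcohol without base should stop at the ester chloride.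

Step 7
Reactants: 9 3-chloro-4-(propan-2-yloxy)cyclobut-3-ene-1,2-dione; 6 1-bromo-3,7,9-trimethoxydibenzo[b,d]furan-2-ol
Product: 10 3-[(1-bromo-3,7,9-trimethoxydibenzo[b,d]furan-2-yl)oxy]-4-(propan-2-yloxy)cyclobut-3-ene-1,2-dione
Conditions: i-Pr2NEt, CH2Cl2, −20 to 0 °C, anhydrous work-up
Reagents that add atoms: none
Why: Addition–elimination of the phenoxide on the remaining vinylogous acid chloride, the reaction type by which aryl squarates are made; chloride leaves far more readily than isopropoxide and the hindered amine does not attack the ring.

Step 8
Reactants: 11 (Z)-1-bromo-2-ethoxyethene; 10 3-[(1-bromo-3,7,9-trimethoxydibenzo[b,d]furan-2-yl)oxy]-4-(propan-2-yloxy)cyclobut-3-ene-1,2-dione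
Product: 14 2-[(1-bromo-3,7,9-trimethoxydibenzo[b,d]furan-2-yl)oxy]-4-[(Z)-2-ethoxyethenyl]-4-methoxy-3-(propan-2-yloxy)cyclobut-2-en-1-one (racemic), via (Z)-2-ethoxyvinyllithium 12 (not isolated), via lithium alkoxide adduct 13 (not isolated)
Conditions: 11, t-BuLi (2.0 equiv), Et2O, −78 °C; cannulate into 10, THF, −78 °C; then MeOTf, −78 to 0 °C; NaHCO3 work-up, Et3N-deactivated silica
Reagents that add atoms: methyl trifluoromethanesulfonate, COS(=O)(=O)C(F)(F)F
Why: Bromine–lithium exchange with retention gives the chelation-stabilised cis-vinyllithium, which adds 1,2 to a squarate carbonyl at −78 °C far faster than it exchanges with the hindered aryl bromide. Attack should go to the carbonyl next to the isopropoxy carbon, which is conjugated with the weaker, twisted aryloxy donor and remote from the aryl group; MeOTf then O-methylates the lithium alkoxide, and the new C4 centre is racemic and is erased in step 9.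

Step 9
Reactants: 14 2-[(1-bromo-3,7,9-trimethoxydibenzo[b,d]furan-2-yl)oxy]-4-[(Z)-2-ethoxyethenyl]-4-methoxy-3-(propan-2-yloxy)cyclobut-2-en-1-one
Product: 17 2-[(1-bromo-3,7,9-trimethoxydibenzo[b,d]furan-2-yl)oxy]-6-ethoxy-4-methoxy-3-(propan-2-yloxy)phenol, via dienylketene 15 (not isolated), via cyclohexa-2,4-dienone tautomer 16 (not isolated)
Conditions: toluene (degassed, base-washed glassware), 110 °C
Reagents that add atoms: none
Why: This is a Moore cyclisation, the thermal ring expansion of a 4-alkenylcyclobutenone to a phenol. Heating cleaves the C1–C4 bond in a conrotatory 4-electron electrocyclic opening to the dienylketene 15. Torquoselectivity sends the donor methoxy group outward, so the ethoxyvinyl group turns inward and lies cis to the ketene-bearing carbon. Ring B then closes by a disrotatory 6-electron electrocyclisation in which the ketene carbon bonds to the ethoxy-bearing vinyl terminus, the only carbon–carbon bond formed, giving dienone 16. Tautomerisation of the single sp3 C–H of 16 aromatises it irreversibly to phenol 17. No stereocentre is formed; the racemic centre of 14 and the Z geometry of the enol ether are both erased. The one selectivity required, outward rotation of the 4-alkoxy group, is inherent in the substrate, and the oxygen pattern was fixed by the regiochemistry of step 8. Acid-free, degassed conditions protect the tertiary allylic ether of 14 and the electron-rich phenol 17.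

Step 10
Reactants: 17 2-[(1-bromo-3,7,9-trimethoxydibenzo[b,d]furan-2-yl)oxy]-6-ethoxy-4-methoxy-3-(propan-2-yloxy)phenol
Product: 18 benzofuro-fused dibenzo[b,e][1,4]dioxin; ring B carries ethoxy beside the new dioxin oxygen, then H, methoxy, and isopropoxy beside the squarate-derived dioxin oxygen; ring C one methoxy; ring D two methoxy groups
Conditions: CuI (20 mol %), N,N-dimethylglycine·HCl, Cs2CO3, 1,4-dioxane (degassed), 100 °C
Reagents that add atoms: none
Why: Intramolecular Ullmann etherification: the only free phenol attacks the bay C–Br bond through monovalent copper and closes the six-membered dioxin, and ring closure relieves the bromine–methoxy bay strain.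

Step 11
Reactants: 18 isopropyl ether of the pentacyclic dioxin
Product: 19 pentacyclic phenol; as 18 with OH in place of isopropoxy
Conditions: BCl3, CH2Cl2, −78 to 0 °C; then MeOH, H2O
Reagents that add atoms: none
Why: BCl3 cleaves secondary alkyl aryl ethers selectively at low temperature, because the isopropyl–oxygen bond ionises far more readily than methyl– or ethyl–oxygen bonds; the methyl and ethyl ethers and all aryl–oxygen bonds should persist.

Step 12
Reactants: 19 pentacyclic phenol; 2 1-bromo-3,5-dimethoxybenzene
Product: 20 hepta-alkyl ether of the target; as 19 with 3,5-dimethoxyphenoxy in place of OH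
Conditions: CuI (10 mol %), picolinic acid, K3PO4, DMSO, 90 °C
Reagents that add atoms: none
Why: Ullmann O-arylation under conditions developed for di-ortho-substituted phenols; 19 has a single hydroxyl and no halogen, so only the intermolecular coupling is possible.

Step 13
Reactants: 20 hepta-alkyl ether of the target
Product: 21 target heptaphenol
Conditions: BBr3 (excess), CH2Cl2, −78 °C to rt; then MeOH, H2O, under argon
Reagents that add atoms: none
Why: BBr3 cleavage of aryl methyl and aryl ethyl ethers by bromide attack at the alkyl carbon; diaryl ether, dioxin and furan C–O bonds offer no alkyl carbon and remain.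

## Compound list

1 | 4-(benzyloxy)-3-methoxyphenol | COc1cc(O)ccc1OCc1ccccc1 | starting material
2 | 1-bromo-3,5-dimethoxybenzene | COc1cc(Br)cc(OC)c1 | starting material
3 | 1-(benzyloxy)-4-(3,5-dimethoxyphenoxy)-2-methoxybenzene | COc1cc(OC)cc(Oc2ccc(OCc3ccccc3)c(OC)c2)c1 | intermediate
4 | 2-(benzyloxy)-3,7,9-trimethoxydibenzo[b,d]furan | COc1cc2oc3cc(OC)cc(OC)c3c2cc1OCc1ccccc1 | intermediate
5 | 3,7,9-trimethoxydibenzo[b,d]furan-2-ol | COc1cc2oc3cc(OC)cc(OC)c3c2cc1O | intermediate
6 | 1-bromo-3,7,9-trimethoxydibenzo[b,d]furan-2-ol | COc1cc2oc3cc(OC)cc(OC)c3c2c(Br)c1O | intermediate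
7 | squaric acid (3,4-dihydroxycyclobut-3-ene-1,2-dione) | OC1=C(O)C(=O)C1=O | starting material
8 | 3,4-dichlorocyclobut-3-ene-1,2-dione | ClC1=C(Cl)C(=O)C1=O | intermediate
9 | 3-chloro-4-(propan-2-yloxy)cyclobut-3-ene-1,2-dione | CC(C)OC1=C(Cl)C(=O)C1=O | intermediate
10 | 3-[(1-bromo-3,7,9-trimethoxydibenzo[b,d]furan-2-yl)oxy]-4-(propan-2-yloxy)cyclobut-3-ene-1,2-dione | CC(C)OC1=C(Oc2c(OC)cc3oc4cc(OC)cc(OC)c4c3c2Br)C(=O)C1=O | intermediate
11 | (Z)-1-bromo-2-ethoxyethene | CCO/C=C\Br | starting material
12 | (Z)-2-ethoxyvinyllithium | CCO/C=C\[Li] | intermediate
13 | lithium alkoxide of the 1,2-adduct of 12 to 10 (racemic) | [Li]OC1(/C=C\OCC)C(OC(C)C)=C(Oc2c(OC)cc3oc4cc(OC)cc(OC)c4c3c2Br)C1=O | intermediate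
14 | 2-[(1-bromo-3,7,9-trimethoxydibenzo[b,d]furan-2-yl)oxy]-4-[(Z)-2-ethoxyethenyl]-4-methoxy-3-(propan-2-yloxy)cyclobut-2-en-1-one (racemic) | O=C1C(Oc2c(OC)cc3oc4cc(OC)cc(OC)c4c3c2Br)=C(OC(C)C)C1(OC)/C=C\OCC | intermediate
15 | (3Z,5Z)-2-[(1-bromo-3,7,9-trimethoxydibenzo[b,d]furan-2-yl)oxy]-6-ethoxy-4-methoxy-3-(propan-2-yloxy)hexa-1,3,5-trien-1-one (dienylketene) | O=C=C(Oc1c(OC)cc2oc3cc(OC)cc(OC)c3c2c1Br)/C(OC(C)C)=C(OC)\C=C/OCC | intermediate
16 | 2-[(1-bromo-3,7,9-trimethoxydibenzo[b,d]furan-2-yl)oxy]-6-ethoxy-4-methoxy-3-(propan-2-yloxy)cyclohexa-2,4-dien-1-one (racemic) | CCOC1C=C(OC)C(OC(C)C)=C(Oc2c(OC)cc3oc4cc(OC)cc(OC)c4c3c2Br)C1=O | intermediate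
17 | 2-[(1-bromo-3,7,9-trimethoxydibenzo[b,d]furan-2-yl)oxy]-6-ethoxy-4-methoxy-3-(propan-2-yloxy)phenol | CCOc1cc(OC)c(OC(C)C)c(Oc2c(OC)cc3oc4cc(OC)cc(OC)c4c3c2Br)c1O | intermediate
18 | benzofuro-fused dibenzo[b,e][1,4]dioxin; ring B: ethoxy, H, methoxy, isopropoxy; ring C: methoxy; ring D: two methoxy | CCOc1cc(OC)c(OC(C)C)c2Oc3c(OC)cc4oc5cc(OC)cc(OC)c5c4c3Oc12 | intermediate
19 | pentacyclic phenol; 18 with OH in place of isopropoxy | CCOc1cc(OC)c(O)c2Oc3c(OC)cc4oc5cc(OC)cc(OC)c5c4c3Oc12 | intermediate
20 | hepta-alkyl ether of the target; 19 with 3,5-dimethoxyphenoxy in place of OH | CCOc1cc(OC)c(Oc2cc(OC)cc(OC)c2)c2Oc3c(OC)cc4oc5cc(OC)cc(OC)c5c4c3Oc12 | intermediate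
21 | CNP0256302.0, the heptaphenol | Oc1cc(O)cc(Oc2c(O)cc(O)c3c2Oc2c(O)cc4oc5cc(O)cc(O)c5c4c2O3)c1 | target

## Step count and risks

Total: 13 steps. Longest linear sequence: 11 steps (steps 1–4 and 7–13, from 1). The squarate branch (steps 5 and 6) joins at step 7.

**Step 9 (key step).** The tertiary methoxy group of 14 is allylic to an enol ether, so traces of acid can ionise it and divert material to enal-type products before the ring opens. The inward Z-ethoxy group may also slow the 6-electron closure and leave the ketene time for side reactions. Fallback: set out from 10, add 12 as in step 8 but quench the alkoxide 13 with buffered aqueous NH4Cl to give the 4-hydroxycyclobutenone F1. Heat F1 in toluene; the hydroxyl is the stronger outward-rotating donor, and this classical hydroxy variant of the ring expansion gives the hydroquinone F2. Methylate F2 once (MeI, K2CO3, acetone) at the hydroxyl with a single ortho substituent, which is less hindered than the one flanked by aryloxy and ethoxy groups; this returns to 17.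

**Step 4.** Bromination may spread to the trialkoxy ring D, or stall at the congested bay carbon, because ring D is itself highly nucleophilic. Fallback by directed metalation: convert 5 with ClCONEt2 and NaH into the diethylcarbamate F3. Lithiate with s-BuLi and TMEDA at −78 °C, where the carbamate directs kinetically to its only free ortho carbon, and quench with 1,2-dibromotetrafluoroethane to give the bromo carbamate F4. Hydrolyse F4 with KOH in aqueous ethanol at reflux to return to 6.

**Step 8.** Bromine–lithium exchange at the aryl bromide of 10, attack at the wrong carbonyl, or displacement of the aryloxide may compete, because the vinyllithium is strongly basic and the aryl ester is activated. Fallback: add lithium ethoxyacetylide (from ethoxyethyne and n-BuLi), which cannot exchange with an aryl bromide, to 10 and cap with MeOTf to give the 4-(ethoxyethynyl)-4-methoxycyclobutenone F5. Semihydrogenate F5 over Pd on CaCO3 poisoned with Pb(OAc)2, with quinoline, to the Z-enol ether; this returns to 14.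

**Step 2.** The dehydrogenative coupling may give low conversion, oligomers, or coupling into the benzyl group, since two C–H bonds must be cleaved on a substrate with several electron-rich sites. Fallback with a prefunctionalised carbon: brominate 1 with NBS para to its methoxy group to give 2-bromo-4-(benzyloxy)-5-methoxyphenol F6. Join F6 to 3,5-dimethoxyphenylboronic acid by Chan–Lam coupling (Cu(OAc)2, pyridine, air, rt), which spares the bromide, to give the bromo diaryl ether F7. Close the furan by direct arylation (Pd(OAc)2, PCy3·HBF4, K2CO3, DMA, 130 °C); this returns to 4.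

**Step 12.** The phenol of 19 is flanked on both sides and electron-rich, so coupling may be slow and oxidative degradation of the phenoxide may take over. Fallback without metal: treat 19 with t-BuOK and (3,5-dimethoxyphenyl)(2,4,6-trimethoxyphenyl)iodonium tosylate in THF at rt. The less electron-rich aryl group is transferred to oxygen, which gives 20 directly; no new compound lies on the way.

## Further compounds

F1 | step 9 | 2-[(1-bromo-3,7,9-trimethoxydibenzo[b,d]furan-2-yl)oxy]-4-[(Z)-2-ethoxyethenyl]-4-hydroxy-3-(propan-2-yloxy)cyclobut-2-en-1-one (racemic) | O=C1C(Oc2c(OC)cc3oc4cc(OC)cc(OC)c4c3c2Br)=C(OC(C)C)C1(O)/C=C\OCC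
F2 | step 9 | 2-[(1-bromo-3,7,9-trimethoxydibenzo[b,d]furan-2-yl)oxy]-6-ethoxy-3-(propan-2-yloxy)benzene-1,4-diol | CCOc1cc(O)c(OC(C)C)c(Oc2c(OC)cc3oc4cc(OC)cc(OC)c4c3c2Br)c1O
F3 | step 4 | 3,7,9-trimethoxydibenzo[b,d]furan-2-yl diethylcarbamate | COc1cc2oc3cc(OC)cc(OC)c3c2cc1OC(=O)N(CC)CC
F4 | step 4 | 1-bromo-3,7,9-trimethoxydibenzo[b,d]furan-2-yl diethylcarbamate | COc1cc2oc3cc(OC)cc(OC)c3c2c(Br)c1OC(=O)N(CC)CC
F5 | step 8 | 2-[(1-bromo-3,7,9-trimethoxydibenzo[b,d]furan-2-yl)oxy]-4-(ethoxyethynyl)-4-methoxy-3-(propan-2-yloxy)cyclobut-2-en-1-one (racemic) | CCOC#CC1(OC)C(OC(C)C)=C(Oc2c(OC)cc3oc4cc(OC)cc(OC)c4c3c2Br)C1=O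
F6 | step 2 | 2-bromo-4-(benzyloxy)-5-methoxyphenol | COc1cc(O)c(Br)cc1OCc1ccccc1
F7 | step 2 | 1-(benzyloxy)-5-bromo-4-(3,5-dimethoxyphenoxy)-2-methoxybenzene | COc1cc(Oc2cc(OC)cc(OC)c2)c(Br)cc1OCc1ccccc1
F0 | step 12 | none | none
A1 | alternative 1 | hepta-O-methyl ether of the target | COc1cc(OC)cc(Oc2c(OC)cc(OC)c3c2Oc2c(OC)cc4oc5cc(OC)cc(OC)c5c4c2O3)c1
A2 | alternative 1 | bromo dibenzodioxin with a 3,5-dimethoxyphenoxy group on ring C beside the bromide | COc1cc(OC)cc(Oc2c(OC)cc(OC)c3c2Oc2c(OC)cc(Oc4cc(OC)cc(OC)c4)c(Br)c2O3)c1
A3 | alternative 2 | 2,3-di-tert-butoxy-7,9-dimethoxydibenzo[b,d]furan-1-ol | COc1cc(OC)c2c(c1)oc1cc(OC(C)(C)C)c(OC(C)(C)C)c(O)c12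
A4 | alternative 2 | 2-(4,6-dimethoxy-1-benzofuran-2-yl)acetyl chloride | COc1cc(OC)c2cc(CC(=O)Cl)oc2c1
A5 | alternative 2 | di-tert-butoxyethyne | CC(C)(C)OC#COC(C)(C)C
A6 | alternative 3 | target skeleton with ring A as 3-ethoxy-5-hydroxyphenyl and six methyl ethers | CCOc1cc(O)cc(Oc2c(OC)cc(OC)c3c2Oc2c(OC)cc4oc5cc(OC)cc(OC)c5c4c2O3)c1
A7 | alternative 3 | ethynyl ether of the hexamethylated pentacyclic phenol | C#COc1c(OC)cc(OC)c2c1Oc1c(OC)cc3oc4cc(OC)cc(OC)c4c3c1O2
A8 | alternative 3 | 3-ethoxycyclobut-2-en-1-one | CCOC1=CC(=O)C1
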